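Target 15 ⇐ thioester 14 by thioester-to-aldehyde reduction: the side-chain formyl group is carried as an S-ethyl thioester, so that only one aldehyde is present when the ring is made.
14 ⇐ enal–ketone 12 + silyl ketene thioacetal 7 in one pot: a conjugate addition makes the exocyclic CH–CH bond with both stereocentres, then an aldol condensation makes the ring C=C bond between the CHO-bearing and the CH2OAc-bearing carbons; the cyclopentene is the only ring and is formed here.
Enabling feature: the ring alkene is the α,β-bond of a cyclopent-1-ene-1-carbaldehyde (α-carbon bears CHO, β-carbon bears CH2OAc and can be a ketone carbon), and the two formyl carbons are 1,5-related through the ring CH; the enamine left at the α-carbon after conjugate addition to an enal therefore sits four bonds from that ketone and closes a five-membered ring.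
12 ⇐ hex-5-ene-1,2-diol (acetylation, oxidation, cross-metathesis with crotonaldehyde); 7 ⇐ geranyl bromide + C3 Grignard reagent (oxidation, thioesterification, geometry-controlled enolisation and silylation).

Key step: step 8

Remark: racemic hex-5-ene-1,2-diol is used because its only stereocentre becomes the ketone carbon in step 6; both enantiomers of the imidazolidinone catalyst of step 8 are taken to be commercial.

Step 1
Reactants: 1 geranyl bromide, (2E)-1-bromo-3,7-dimethylocta-2,6-diene; 2 3-chloropropan-1-ol
Product: 4 (5E)-6,10-dimethylundeca-5,9-dien-1-ol, via chloromagnesium 3-(chloromagnesio)propan-1-olate 3 (not isolated)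
Conditions: 2, i-PrMgCl (1.0 equiv), THF, −20 °C, then Mg, reflux; then 1, Li2CuCl4 (3 mol%), THF, −30 → 0 °C; aq. NH4Cl
Reagents that add atoms: none
Why: Copper-catalysed (Kochi-type) coupling of the alkoxide-protected Grignard reagent 3 with the primary allylic bromide should take place at the unhindered CH2 carbon (SN2 rather than SN2′) with retention of the (E)-trisubstituted alkene, so that the C13 chain with its terminal hydroxyl is made in one operation.

Step 2
Reactants: 4 (5E)-6,10-dimethylundeca-5,9-dien-1-ol
Product: 5 (5E)-6,10-dimethylundeca-5,9-dienoic acid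
Conditions: TEMPO (20 mol%), PhI(OAc)2 (2.2 equiv), MeCN/H2O (1:1), rt
Reagents that add atoms: water, O
Why: Oxoammonium (TEMPO) oxidation should carry the primary alcohol through the aldehyde hydrate to the acid while leaving the two trisubstituted alkenes untouched.

Step 3
Reactants: 5 (5E)-6,10-dimethylundeca-5,9-dienoic acid
Product: 6 S-ethyl (5E)-6,10-dimethylundeca-5,9-dienethioate
Conditions: EtSH (1.5 equiv), DCC (1.1 equiv), DMAP (10 mol%), CH2Cl2, 0 °C → rt
Reagents that add atoms: ethanethiol, CCS
Why: Steglich-type carbodiimide coupling with DMAP acyl transfer should give the S-ethyl thioester, the carboxyl form that can be enolised in step 4 and reduced to the aldehyde in step 9.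

Step 4
Reactants: 6 S-ethyl (5E)-6,10-dimethylundeca-5,9-dienethioate
Product: 7 tert-butyl{[(1E,5E)-1-(ethylsulfanyl)-6,10-dimethylundeca-1,5,9-trien-1-yl]oxy}dimethylsilane (alkyl chain cis to the silyloxy group)
Conditions: LiN(i-Pr)2 (1.1 equiv), THF/HMPA (4:1), −78 °C; then t-BuMe2SiCl, −78 °C → rt; non-aqueous work-up
Reagents that add atoms: tert-butyldimethylsilyl chloride, CC(C)(C)[Si](C)(C)Cl
Why: Ireland-type kinetic enolisation in the presence of HMPA goes through an open, non-chelated transition state and should give the enolate with the chain cis to oxygen, which O-silylation fixes as the (1E) silyl ketene thioacetal (sulfur outranks oxygen in the descriptor).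

Step 5
Reactants: 8 hex-5-ene-1,2-diol (racemic)
Product: 9 2-hydroxyhex-5-en-1-yl acetate (racemic)
Conditions: AcCl (1.05 equiv), 2,4,6-collidine, CH2Cl2, −78 °C
Reagents that add atoms: acetyl chloride, CC(=O)Cl
Why: An acyl chloride with a hindered pyridine base at low temperature should acylate the primary hydroxyl selectively over the secondary one (kinetically controlled monoacylation of a 1,2-diol).

Step 6
Reactants: 9 2-hydroxyhex-5-en-1-yl acetate
Product: 10 2-oxohex-5-en-1-yl acetate
Conditions: Dess–Martin periodinane (1.2 equiv), CH2Cl2, 0 °C → rt
Reagents that add atoms: none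
Why: Dess–Martin oxidation of the secondary alcohol under neutral conditions should give the α-acetoxy ketone without touching the terminal alkene or moving the acetate.

Step 7
Reactants: 10 2-oxohex-5-en-1-yl acetate; 11 (E)-but-2-enal (crotonaldehyde, 5 equiv)
Product: 12 (5E)-2,7-dioxohept-5-en-1-yl acetate
Conditions: second-generation Hoveyda–Grubbs catalyst RuCl2(H2IMes)(=CH-C6H4-2-O-i-Pr) (3 mol%), CH2Cl2, 40 °C
Reagents that add atoms: none
Why: Olefin cross-metathesis of the terminal alkene with excess crotonaldehyde, driven by loss of propene, should give the (E)-enal as the thermodynamically preferred isomer, the ketone and the acetate being inert to the ruthenium carbene.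

Step 8
Reactants: 12 (5E)-2,7-dioxohept-5-en-1-yl acetate; 7 silyl ketene thioacetal (1.5 equiv)
Product: 14 S-ethyl (2S,5E)-2-[(1R)-3-(acetoxymethyl)-2-formylcyclopent-2-en-1-yl]-6,10-dimethylundeca-5,9-dienethioate, via open-chain keto aldehyde 13 (not isolated)
Conditions: (2R,5R)-5-benzyl-2-tert-butyl-3-methylimidazolidin-4-one·CCl3CO2H (20 mol%), H2O (2 equiv), CH2Cl2, −60 °C; then Bn2NH·CF3CO2H (0.5 equiv), 23 → 40 °C
Reagents that add atoms: none
Why: The imidazolidinone salt converts 12 into an (E)-iminium ion, the nucleophilic carbon of 7 adds to its β-carbon through an open transition state (Mukaiyama–Michael addition), water takes up the silyl group and hydrolysis releases 13; the dibenzylammonium salt then turns the CH2–CHO group of 13 into an enamine that adds to the α-acetoxy ketone, and E1cB loss of water from the aldol gives the conjugated enal and with it the ring C=C bond. The closest known reaction types are the imidazolidinone-catalysed Mukaiyama–Michael addition of S-alkyl silyl ketene thioacetals to β-alkyl enals and the ammonium-salt-mediated aldol condensation of 6-oxoalkanals to 2-substituted cyclopent-1-ene-1-carbaldehydes. The cyclopentene closes in the 5-(enolexo)-exo-trig mode, the aldehyde α-carbon being the nucleophile and the ketone carbon the electrophile. The ring stereocentre is controlled by the catalyst, whose benzyl group in the (2R,5R) series is expected to shield the Re face of the β-carbon so that 7 adds to the Si face; the side-chain stereocentre is controlled by the (1E) geometry of 7, since in the antiperiplanar open transition state its chain lies anti to the β-substituent of the enal and the bulky silyloxy group, cis to that chain, points away from it (anti adduct, an assignment that rests on this model). The step needs anti simple diastereoselection, enamine formation at one aldehyde only, and survival of the thioester, the acetate and the new α-stereocentre; these are secured by the geometric purity of 7, by the masking of the second formyl group as a thioester that cannot form an enamine, and by the weakly acidic, non-nucleophilic ammonium-salt medium.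

Step 9
Reactants: 14 S-ethyl (2S,5E)-2-[(1R)-3-(acetoxymethyl)-2-formylcyclopent-2-en-1-yl]-6,10-dimethylundeca-5,9-dienethioate
Product: 15 [(3R)-2-formyl-3-[(2S,5E)-6,10-dimethyl-1-oxoundeca-5,9-dien-2-yl]cyclopent-1-en-1-yl]methyl acetate
Conditions: Et3SiH (3 equiv), 10% Pd/C (5 mol% Pd), acetone, rt
Reagents that add atoms: none
Why: Fukuyama reduction (insertion of palladium into the C–S bond, hydride transfer from the silane, reductive elimination) should convert the thioester into the aldehyde under neutral conditions that leave the enal, the acetate and the trisubstituted alkenes alone and do not epimerise the α-formyl stereocentre.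

Compound list
1 | geranyl bromide, (2E)-1-bromo-3,7-dimethylocta-2,6-diene | CC(C)=CCC/C(C)=C/CBr | starting material
2 | 3-chloropropan-1-ol | OCCCCl | starting material
3 | chloromagnesium 3-(chloromagnesio)propan-1-olate | Cl[Mg]CCCO[Mg]Cl | intermediate (not isolated)
4 | (5E)-6,10-dimethylundeca-5,9-dien-1-ol | OCCCC/C=C(\C)CCC=C(C)C | intermediate
5 | (5E)-6,10-dimethylundeca-5,9-dienoic acid | OC(=O)CCC/C=C(\C)CCC=C(C)C | intermediate
6 | S-ethyl (5E)-6,10-dimethylundeca-5,9-dienethioate | CCSC(=O)CCC/C=C(\C)CCC=C(C)C | intermediate
7 | tert-butyl{[(1E,5E)-1-(ethylsulfanyl)-6,10-dimethylundeca-1,5,9-trien-1-yl]oxy}dimethylsilane | CCS/C(O[Si](C)(C)C(C)(C)C)=C/CC/C=C(\C)CCC=C(C)C | intermediate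
8 | hex-5-ene-1,2-diol (racemic) | OCC(O)CCC=C | starting material
9 | 2-hydroxyhex-5-en-1-yl acetate (racemic) | CC(=O)OCC(O)CCC=C | intermediate
10 | 2-oxohex-5-en-1-yl acetate | CC(=O)OCC(=O)CCC=C | intermediate
11 | (E)-but-2-enal | C/C=C/C=O | starting material
12 | (5E)-2,7-dioxohept-5-en-1-yl acetate | CC(=O)OCC(=O)CC/C=C/C=O | intermediate
13 | S-ethyl (2S,5E)-2-[(3S)-7-acetoxy-1,6-dioxoheptan-3-yl]-6,10-dimethylundeca-5,9-dienethioate | O=CC[C@@H]([C@@H](C(=O)SCC)CC/C=C(\C)CCC=C(C)C)CCC(=O)COC(C)=O | intermediate (not isolated)
14 | S-ethyl (2S,5E)-2-[(1R)-3-(acetoxymethyl)-2-formylcyclopent-2-en-1-yl]-6,10-dimethylundeca-5,9-dienethioate | CC(=O)OCC1=C(C=O)[C@@H]([C@@H](C(=O)SCC)CC/C=C(\C)CCC=C(C)C)CC1 | intermediate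
15 | [(3R)-2-formyl-3-[(2S,5E)-6,10-dimethyl-1-oxoundeca-5,9-dien-2-yl]cyclopent-1-en-1-yl]methyl acetate | CC(=O)OCC1=C(C=O)[C@@H]([C@@H](C=O)CC/C=C(\C)CCC=C(C)C)CC1 | target

Total step count: 9. Longest linear sequence: 6 steps (1, 2, 3, 4, 8, 9).

Steps most likely to fail

Step 8. The simple diastereoselection of the C–C bond formation between the enolsilane carbon and the iminium β-carbon may be low or may run in the opposite sense, because it rests on the geometry of 7 and on an open transition state. Facial control may also be eroded by uncatalysed background addition. The fallback sets the side-chain stereocentre under thermodynamic instead of kinetic control. It sets out from 14, obtained together with its side-chain epimer S-ethyl (2R,5E)-2-[(1R)-3-(acetoxymethyl)-2-formylcyclopent-2-en-1-yl]-6,10-dimethylundeca-5,9-dienethioate F1. The mixture is reduced as in step 9 to 15 and the epimeric dialdehyde [(3R)-2-formyl-3-[(2R,5E)-6,10-dimethyl-1-oxoundeca-5,9-dien-2-yl]cyclopent-1-en-1-yl]methyl acetate F2. After separation, F2 is equilibrated at its formyl-bearing stereocentre through the enamine (Bn2NH·CF3CO2H cat., CH2Cl2, rt), which should leave the ring stereocentre untouched because it has no acidifying neighbour, and is separated again. Repetition should funnel the material to 15, where the route is rejoined.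

Step 9. Zerovalent palladium may ionise the allylic acetate, with hydride capture leading to deoxygenation, or the silane may reduce the enal in conjugate fashion or over-reduce the new formyl group. The fallback moves the reduction in front of the ring closure. Step 8 is stopped after its first stage and 13 is isolated; it has neither an allylic acetate nor an enal. Fukuyama reduction of 13 (Et3SiH, Pd/C, acetone) should give the keto dialdehyde (5S,6S,9E)-6-formyl-10,14-dimethyl-2-oxo-5-(2-oxoethyl)pentadeca-9,13-dien-1-yl acetate F3. Treatment of F3 with Bn2NH·CF3CO2H should close the ring to 15, where the route is rejoined. Only the unbranched CH2–CHO group can give an aldol that dehydrates to a conjugated enal, whereas the α-branched formyl group forms its enamine slowly and can add to the ketone only reversibly.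

Step 4. Enolate geometry may leak to the isomer with the chain cis to sulfur, and C-silylation, Claisen self-condensation or hydrolysis of 7 on isolation may intervene. The fallback makes the same geometry by 1,4-hydrosilylation instead of enolisation; it sets out from 6 and returns at 7. Selenenylation of 6 (LiN(i-Pr)2, THF, −78 °C; PhSeBr) should give S-ethyl (5E)-6,10-dimethyl-2-(phenylselanyl)undeca-5,9-dienethioate F4. Oxidation and syn-elimination of the selenoxide (H2O2, pyridine, CH2Cl2, 0 °C) should give S-ethyl (2E,5E)-6,10-dimethylundeca-2,5,9-trienethioate F5. Conjugate hydrosilylation of F5 (t-BuMe2SiH, RhCl(PPh3)3 cat., toluene, 60 °C) through the s-cis conformer should place the chain cis to the silyloxy group and so deliver 7.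

Further compounds
F1 | step 8 | S-ethyl (2R,5E)-2-[(1R)-3-(acetoxymethyl)-2-formylcyclopent-2-en-1-yl]-6,10-dimethylundeca-5,9-dienethioate | CC(=O)OCC1=C(C=O)[C@@H]([C@H](C(=O)SCC)CC/C=C(\C)CCC=C(C)C)CC1
F2 | step 8 | [(3R)-2-formyl-3-[(2R,5E)-6,10-dimethyl-1-oxoundeca-5,9-dien-2-yl]cyclopent-1-en-1-yl]methyl acetate | CC(=O)OCC1=C(C=O)[C@@H]([C@H](C=O)CC/C=C(\C)CCC=C(C)C)CC1
F3 | step 9 | (5S,6S,9E)-6-formyl-10,14-dimethyl-2-oxo-5-(2-oxoethyl)pentadeca-9,13-dien-1-yl acetate | O=CC[C@@H]([C@@H](C=O)CC/C=C(\C)CCC=C(C)C)CCC(=O)COC(C)=O
F4 | step 4 | S-ethyl (5E)-6,10-dimethyl-2-(phenylselanyl)undeca-5,9-dienethioate (racemic) | CCSC(=O)C([Se]c1ccccc1)CC/C=C(\C)CCC=C(C)C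
F5 | step 4 | S-ethyl (2E,5E)-6,10-dimethylundeca-2,5,9-trienethioate | CCSC(=O)/C=C/C/C=C(\C)CCC=C(C)C
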